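**Retrosynthetic overview**

1. The target ⇐ desilylation and 11‑O‑acetylation of a bicyclic 3‑O‑silyl 11‑hydroxy lactone.
2. Both rings come from one acyclic ynal in one flask: first the 14‑membered carbocycle by nickel‑catalysed reductive alkyne–aldehyde coupling (C3–C4; sets C3 and the E‑C4=C5 olefin), then the seven‑membered lactone by malonate hydrolysis, decarboxylative methylenation and transannular opening of the (11S,12S)‑epoxide at C12 with inversion.
3. The acyclic ynal ⇐ organocatalytic Michael addition of dimethyl malonate (masked acrylic acid) to an enal (sets C1) ⇐ Wittig homologation ⇐ ester reduction.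
4. The but‑2‑ynyl terminus ⇐ Stille coupling at the allylic acetate; the epoxide ⇐ Shi epoxidation of C11=C12 (C7=C8 is deactivated by the acetate).
5. The diene ester ⇐ geranyl acetate by SeO2 oxidation, Appel bromination and ester‑enolate alkylation.

Assumption: atom labels C1–C20 are those of the cembrane skeleton of the target (C1 bears the acrylate carbon C15, C3 is the carbinol, C11 the acetoxy carbon, C12 the lactone carbon) and are used for every intermediate.

**Route**

Step 1
Reactants: 1 geranyl acetate [(2E)-3,7-dimethylocta-2,6-dien-1-yl acetate]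
Product: 2 (2E,6E)-8-hydroxy-3,7-dimethylocta-2,6-dien-1-yl acetate
Conditions: SeO2 (cat.), t-BuOOH, salicylic acid (cat.), CH2Cl2, rt
Reagents that add atoms: tert-butyl hydroperoxide, CC(C)(C)OO
Why: Sharpless SeO2/t-BuOOH allylic oxidation (ene reaction then [2,3]-shift) hydroxylates the E-methyl of the electron-rich terminal olefin, the acetate-bearing olefin being deactivated.

Step 2
Reactants: 2 (2E,6E)-8-hydroxy-3,7-dimethylocta-2,6-dien-1-yl acetate
Product: 3 (2E,6E)-8-bromo-3,7-dimethylocta-2,6-dien-1-yl acetate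
Conditions: CBr4, PPh3, CH2Cl2, 0 °C
Reagents that add atoms: carbon tetrabromide, BrC(Br)(Br)Br
Why: Appel bromination of the primary allylic alcohol under neutral conditions, without allylic transposition or loss of the acetate.

Step 3
Reactants: 3 (2E,6E)-8-bromo-3,7-dimethylocta-2,6-dien-1-yl acetate; 4 ethyl acetate
Product: 6 ethyl (4E,8E)-10-acetoxy-4,8-dimethyldeca-4,8-dienoate, via lithium enolate of ethyl acetate 5 (not isolated)
Conditions: LiN(i-Pr)2, THF, −78 °C; then 3, DMPU, −78 to −40 °C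
Reagents that add atoms: none
Why: SN2 alkylation of the ester enolate by the primary allylic bromide at −78 °C outpaces Claisen attack on the acetate and leaves both E olefins untouched (forms C13–C14).

Step 4
Reactants: 6 ethyl (4E,8E)-10-acetoxy-4,8-dimethyldeca-4,8-dienoate
Product: 7 ethyl 3-{(2S,3S)-3-[(3E)-5-acetoxy-3-methylpent-3-en-1-yl]-2-methyloxiran-2-yl}propanoate
Conditions: 1,2:4,5-di-O-isopropylidene-β-L-erythro-2,3-hexodiulo-2,6-pyranose (30 mol %), KHSO5 (as 2KHSO5·KHSO4·K2SO4), K2CO3, Bu4NHSO4, MeCN–CH2(OMe)2–aq. Na2B4O7, 0 °C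
Reagents that add atoms: potassium peroxymonosulfate, [K+].[O-]OS(=O)(=O)O
Why: Shi asymmetric epoxidation: the chiral dioxirane attacks only the electron-rich C11=C12 olefin (C7=C8 is deactivated by the allylic acetate) through the spiro transition state, and the L-fructose-derived ketone gives the (11S,12S)-epoxide.

Step 5
Reactants: 7 ethyl 3-{(2S,3S)-3-[(3E)-5-acetoxy-3-methylpent-3-en-1-yl]-2-methyloxiran-2-yl}propanoate; 8 tributyl(prop-1-yn-1-yl)stannane
Product: 9 ethyl 3-{(2S,3S)-2-methyl-3-[(3E)-3-methyloct-3-en-6-yn-1-yl]oxiran-2-yl}propanoate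
Conditions: Pd2(dba)3 (5 mol %), LiCl, DMF, 40 °C
Reagents that add atoms: none
Why: Stille coupling through the π-allylpalladium formed from the allylic acetate; the alkynyl group transfers fastest from tin and is delivered to the primary terminus (C6) with retention of the E olefin.

Step 6
Reactants: 9 ethyl 3-{(2S,3S)-2-methyl-3-[(3E)-3-methyloct-3-en-6-yn-1-yl]oxiran-2-yl}propanoate
Product: 10 3-{(2S,3S)-2-methyl-3-[(3E)-3-methyloct-3-en-6-yn-1-yl]oxiran-2-yl}propanal
Conditions: i-Bu2AlH, CH2Cl2, −78 °C; aq. KNaC4H4O6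
Reagents that add atoms: none
Why: Partial ester reduction via the tetrahedral aluminium hemiacetal that is stable at −78 °C; the trisubstituted epoxide and the alkyne are inert.

Step 7
Reactants: 10 3-{(2S,3S)-2-methyl-3-[(3E)-3-methyloct-3-en-6-yn-1-yl]oxiran-2-yl}propanal; 11 2-(triphenyl-λ5-phosphanylidene)acetaldehyde
Product: 12 (2E)-5-{(2S,3S)-2-methyl-3-[(3E)-3-methyloct-3-en-6-yn-1-yl]oxiran-2-yl}pent-2-enal
Conditions: toluene, 80 °C
Reagents that add atoms: none
Why: Wittig olefination with the stabilised formyl ylide gives the E-enal (C1=C2) under neutral conditions.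

Step 8
Reactants: 12 (2E)-5-{(2S,3S)-2-methyl-3-[(3E)-3-methyloct-3-en-6-yn-1-yl]oxiran-2-yl}pent-2-enal; 13 dimethyl malonate
Product: 14 dimethyl 2-[(3R)-1-{(2S,3S)-2-methyl-3-[(3E)-3-methyloct-3-en-6-yn-1-yl]oxiran-2-yl}-5-oxopentan-3-yl]propanedioate
Conditions: (S)-2-[bis(3,5-bis(trifluoromethyl)phenyl)(trimethylsilyloxy)methyl]pyrrolidine (10 mol %), EtOH, 0 °C
Reagents that add atoms: none
Why: Jørgensen–Hayashi iminium-catalysed Michael addition: the bulky silyloxydiarylmethyl group of the (S)-catalyst shields one face of the E-iminium, so the malonate adds to C1 from the open face and gives 1R.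

Step 9
Reactants: 14 dimethyl 2-[(3R)-1-{(2S,3S)-2-methyl-3-[(3E)-3-methyloct-3-en-6-yn-1-yl]oxiran-2-yl}-5-oxopentan-3-yl]propanedioate
Product: 18 11-O-deacetyl-3-O-(triisopropylsilyl) derivative of the target, via macrocyclic epoxy malonate silyl ether 15 (not isolated), via macrocyclic epoxy malonic acid 16 (not isolated), via macrocyclic epoxy acrylic acid 17 (not isolated)
Conditions: Ni(cod)2 (20 mol %), 1,3-dimesitylimidazol-2-ylidene (20 mol %), i-Pr3SiH, THF, 0.005 M, rt; then LiOH, MeOH–H2O, 40 °C; then AcOH, Et2NH (cat.), aq. CH2O, 60 °C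
Reagents that add atoms: triisopropylsilane, CC(C)[SiH](C(C)C)C(C)C; lithium hydroxide, [Li+].[OH-]; formaldehyde, C=O
Why: Montgomery-type nickel-catalysed reductive ynal macrocyclisation closes the 14-membered ring with the small carbene ligand directing C–C bond formation to the methyl-bearing alkyne carbon and syn addition giving the E-C4=C5 olefin, C3 being set (3S, Re-face attack on the aldehyde) under control of the 1R centre in the macrocyclic transition state and trapped as its silyl ether; saponification and Mannich-type decarboxylative methylenation then unveil the acrylic acid, which opens the epoxide transannularly (7-exo) at the tertiary C12 with inversion to close the seven-membered lactone (12R, 11S retained).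

Step 10
Reactants: 18 11-O-deacetyl-3-O-(triisopropylsilyl) derivative of the target
Product: 19 3-O-(triisopropylsilyl) derivative of the target
Conditions: Ac2O, DMAP, pyridine, CH2Cl2, rt
Reagents that add atoms: acetic anhydride, CC(=O)OC(C)=O
Why: DMAP-catalysed acetylation of the only free hydroxyl (C11), with no stereocentre touched.

Step 11
Reactants: 19 3-O-(triisopropylsilyl) derivative of the target
Product: 20 target
Conditions: HF·pyridine, THF–pyridine, 0 °C to rt
Reagents that add atoms: none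
Why: Buffered fluoride desilylation frees the allylic C3 hydroxyl without base, so the acetate and the α-methylene lactone survive.

**Compound list**

1 | geranyl acetate, (2E)-3,7-dimethylocta-2,6-dien-1-yl acetate | CC(=O)OC/C=C(\C)CCC=C(C)C | starting material
2 | (2E,6E)-8-hydroxy-3,7-dimethylocta-2,6-dien-1-yl acetate | CC(=O)OC/C=C(\C)CC/C=C(\C)CO | intermediate
3 | (2E,6E)-8-bromo-3,7-dimethylocta-2,6-dien-1-yl acetate | CC(=O)OC/C=C(\C)CC/C=C(\C)CBr | intermediate
4 | ethyl acetate | CCOC(C)=O | starting material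
5 | lithium 1-ethoxyethen-1-olate (lithium enolate of ethyl acetate) | [Li+].[O-]C(=C)OCC | intermediate
6 | ethyl (4E,8E)-10-acetoxy-4,8-dimethyldeca-4,8-dienoate | CCOC(=O)CC/C(C)=C/CC/C(C)=C/COC(C)=O | intermediate
7 | ethyl 3-{(2S,3S)-3-[(3E)-5-acetoxy-3-methylpent-3-en-1-yl]-2-methyloxiran-2-yl}propanoate | CCOC(=O)CC[C@]1(C)O[C@H]1CC/C(C)=C/COC(C)=O | intermediate
8 | tributyl(prop-1-yn-1-yl)stannane | CC#C[Sn](CCCC)(CCCC)CCCC | starting material
9 | ethyl 3-{(2S,3S)-2-methyl-3-[(3E)-3-methyloct-3-en-6-yn-1-yl]oxiran-2-yl}propanoate | CCOC(=O)CC[C@]1(C)O[C@H]1CC/C(C)=C/CC#CC | intermediate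
10 | 3-{(2S,3S)-2-methyl-3-[(3E)-3-methyloct-3-en-6-yn-1-yl]oxiran-2-yl}propanal | O=CCC[C@]1(C)O[C@H]1CC/C(C)=C/CC#CC | intermediate
11 | 2-(triphenyl-λ5-phosphanylidene)acetaldehyde | O=CC=P(c1ccccc1)(c1ccccc1)c1ccccc1 | starting material
12 | (2E)-5-{(2S,3S)-2-methyl-3-[(3E)-3-methyloct-3-en-6-yn-1-yl]oxiran-2-yl}pent-2-enal | O=C/C=C/CC[C@]1(C)O[C@H]1CC/C(C)=C/CC#CC | intermediate
13 | dimethyl malonate | COC(=O)CC(=O)OC | starting material
14 | dimethyl 2-[(3R)-1-{(2S,3S)-2-methyl-3-[(3E)-3-methyloct-3-en-6-yn-1-yl]oxiran-2-yl}-5-oxopentan-3-yl]propanedioate | COC(=O)C(C(=O)OC)[C@@H](CC=O)CC[C@]1(C)O[C@H]1CC/C(C)=C/CC#CC | intermediate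
15 | dimethyl 2-[(1R,3S,4E,7E,11S,12S)-11,12-epoxy-4,8,12-trimethyl-3-(triisopropylsilyloxy)cyclotetradeca-4,7-dien-1-yl]propanedioate | COC(=O)C(C(=O)OC)[C@H]1C[C@H](O[Si](C(C)C)(C(C)C)C(C)C)/C(C)=C/C/C=C(\C)CC[C@@H]2O[C@@]2(C)CC1 | intermediate
16 | 2-[(1R,3S,4E,7E,11S,12S)-11,12-epoxy-4,8,12-trimethyl-3-(triisopropylsilyloxy)cyclotetradeca-4,7-dien-1-yl]propanedioic acid | OC(=O)C(C(O)=O)[C@H]1C[C@H](O[Si](C(C)C)(C(C)C)C(C)C)/C(C)=C/C/C=C(\C)CC[C@@H]2O[C@@]2(C)CC1 | intermediate
17 | 2-[(1R,3S,4E,7E,11S,12S)-11,12-epoxy-4,8,12-trimethyl-3-(triisopropylsilyloxy)cyclotetradeca-4,7-dien-1-yl]prop-2-enoic acid | C=C(C(=O)O)[C@H]1C[C@H](O[Si](C(C)C)(C(C)C)C(C)C)/C(C)=C/C/C=C(\C)CC[C@@H]2O[C@@]2(C)CC1 | intermediate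
18 | 11-O-deacetyl-3-O-(triisopropylsilyl) derivative of the target: (1R,3S,4E,7E,11S,12R) bicyclic ε-lactone (C16 acyl on O–C12) with 11-OH and 3-OSi(i-Pr)3 | C=C1C(=O)O[C@]2(C)CC[C@@H]1C[C@H](O[Si](C(C)C)(C(C)C)C(C)C)/C(C)=C/C/C=C(\C)CC[C@@H]2O | intermediate
19 | 3-O-(triisopropylsilyl) derivative of the target | C=C1C(=O)O[C@]2(C)CC[C@@H]1C[C@H](O[Si](C(C)C)(C(C)C)C(C)C)/C(C)=C/C/C=C(\C)CC[C@@H]2OC(C)=O | intermediate
20 | target (1R,3S,4E,7E,11S,12R) | C=C1C(=O)O[C@]2(C)CC[C@@H]1C[C@H](O)/C(C)=C/C/C=C(\C)CC[C@@H]2OC(C)=O | target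

**Step count and weak points**

Total steps: 11. Longest linear sequence: 11 steps (1 to 20).

Steps most likely to fail:

Step 9. The C3 configuration rests on substrate control in the macrocyclisation, and the acidic malonate C–H may slow the nickel catalyst. Fallback: set out from 14 and cyclise with Ni(cod)2, PBu3 and Et3B to the free macrocyclic alcohol as a C3 epimer mixture, dimethyl 2-[(1R,3RS,4E,7E,11S,12S)-11,12-epoxy-3-hydroxy-4,8,12-trimethylcyclotetradeca-4,7-dien-1-yl]propanedioate F1. Oxidise this with Dess–Martin periodinane to the macrocyclic enone F2. Reduce the enone under reagent control with (R)-2-methyl-CBS-oxazaborolidine and catecholborane to the (3S)-alcohol F3. Silylate with i-Pr3SiOTf and 2,6-lutidine, which comes back to the route at 15; 15 is then taken through the hydrolysis, methylenation and lactonisation stages as before.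

Step 5. Allylic acetates are sluggish Stille partners and the π-allyl intermediate can erode the E geometry. Fallback: set out from 7 and remove the acetate with K2CO3 in EtOH to give the allylic alcohol ethyl 3-{(2S,3S)-3-[(3E)-5-hydroxy-3-methylpent-3-en-1-yl]-2-methyloxiran-2-yl}propanoate F4. Convert it with MsCl, Et3N and LiCl into the allylic chloride F5. Couple this by SN2 substitution with CH3C≡CMgBr and catalytic CuI at −30 °C, which comes back to the route at 9.

Step 3. The enolate may attack the allylic acetate, and step 1 before it is only moderate in yield. Fallback: set out from 1 and cleave the electron-rich terminal olefin selectively with O3 (pyridine, CH2Cl2, −78 °C; Me2S) to the aldehyde (2E)-3-methyl-6-oxohex-2-en-1-yl acetate F6. Add CH2=C(CH3)MgBr at −78 °C to give the allylic alcohol (2E)-6-hydroxy-3,7-dimethylocta-2,7-dien-1-yl acetate F7. A Johnson–Claisen rearrangement (MeC(OEt)3, cat. EtCO2H, 140 °C) builds the E-C11=C12 olefin and the ester and comes back to the route at 6.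

Further compounds

F1 | step 9 | dimethyl 2-[(1R,3RS,4E,7E,11S,12S)-11,12-epoxy-3-hydroxy-4,8,12-trimethylcyclotetradeca-4,7-dien-1-yl]propanedioate | COC(=O)C(C(=O)OC)[C@H]1CC(O)/C(C)=C/C/C=C(\C)CC[C@@H]2O[C@@]2(C)CC1
F2 | step 9 | dimethyl 2-[(1R,4E,7E,11S,12S)-11,12-epoxy-4,8,12-trimethyl-3-oxocyclotetradeca-4,7-dien-1-yl]propanedioate | COC(=O)C(C(=O)OC)[C@H]1CC(=O)/C(C)=C/C/C=C(\C)CC[C@@H]2O[C@@]2(C)CC1
F3 | step 9 | dimethyl 2-[(1R,3S,4E,7E,11S,12S)-11,12-epoxy-3-hydroxy-4,8,12-trimethylcyclotetradeca-4,7-dien-1-yl]propanedioate | COC(=O)C(C(=O)OC)[C@H]1C[C@H](O)/C(C)=C/C/C=C(\C)CC[C@@H]2O[C@@]2(C)CC1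
F4 | step 5 | ethyl 3-{(2S,3S)-3-[(3E)-5-hydroxy-3-methylpent-3-en-1-yl]-2-methyloxiran-2-yl}propanoate | CCOC(=O)CC[C@]1(C)O[C@H]1CC/C(C)=C/CO
F5 | step 5 | ethyl 3-{(2S,3S)-3-[(3E)-5-chloro-3-methylpent-3-en-1-yl]-2-methyloxiran-2-yl}propanoate | CCOC(=O)CC[C@]1(C)O[C@H]1CC/C(C)=C/CCl
F6 | step 3 | (2E)-3-methyl-6-oxohex-2-en-1-yl acetate | O=CCC/C(C)=C/COC(C)=O
F7 | step 3 | (2E)-6-hydroxy-3,7-dimethylocta-2,7-dien-1-yl acetate (racemic at the carbinol) | CC(=C)C(O)CC/C(C)=C/COC(C)=O
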